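## Retrosynthetic overview

1. Target 25 ⇐ desilylation, 1(10)-epoxidation and C8 methacrylation of the macrocyclic triene lactone 21.
2. 21 ⇐ SmI2 ketyl–olefin radical macrocyclisation forming C7–C8: the C8 ketyl of seco-aldehyde 19 adds to the butenolide, and loss of the C13 silyloxy group unveils the α-methylene lactone.
3. 19 ⇐ asymmetric Ni/Cr coupling (C3–C4) of butenolide alkenyl bromide 10 with aldehyde 17, which comes from but-3-yn-1-ol by carboalumination and oxirane opening.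
4. 10 ⇐ I-selective carbonylative lactonisation of the Br/I-differentiated divinyl carbinol 9 ⇐ asymmetric alkynylation of bromo-enal 5; both arms come from propargyl alcohol.
5. Ring order: butenolide (step 6), then the ten-membered carbocycle (step 12), then the epoxide (step 14).

Assumption: atoms are labelled with germacrane numbering (C1–C15); the facial sense of the two chiral catalysts (ProPhenol in step 4, Kishi ligand in step 10) is taken from their standard models, and the antipodal ligand is used if a sense proves opposite.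

## Route

Step 1
Reactants: 1 prop-2-yn-1-ol
Product: 2 tert-butyldimethyl(prop-2-yn-1-yloxy)silane
Conditions: TBSCl, imidazole, CH2Cl2, 0 °C to rt
Reagents that add atoms: tert-butyldimethylsilyl chloride, CC(C)(C)[Si](C)(C)Cl
Why: Standard silyl ether protection of a primary alcohol; the same ether later serves as both the C15 and the C13 oxygen carrier.

Step 2
Reactants: 2 tert-butyldimethyl(prop-2-yn-1-yloxy)silane
Product: 4 4-[(tert-butyldimethylsilyl)oxy]but-2-ynal, via lithium acetylide 3 (not isolated)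
Conditions: n-BuLi, THF, −78 °C; DMF, −78 to 0 °C; reverse quench into aq. KH2PO4
Reagents that add atoms: N,N-dimethylformamide, CN(C)C=O
Why: Formylation of a lithium acetylide with DMF; the buffered reverse quench releases the ynal without conjugate addition of dimethylamine.

Step 3
Reactants: 4 4-[(tert-butyldimethylsilyl)oxy]but-2-ynal
Product: 5 (Z)-3-bromo-4-[(tert-butyldimethylsilyl)oxy]but-2-enal
Conditions: LiBr, AcOH, MeCN, rt
Reagents that add atoms: lithium bromide, [Li+].[Br-]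
Why: Anti-hydrobromination of an electron-poor alkyne (bromide conjugate addition, then protonation) gives the Z β-bromo enal, which fixes the later C4=C5 geometry (Br cis to the future C6).

Step 4
Reactants: 5 (Z)-3-bromo-4-[(tert-butyldimethylsilyl)oxy]but-2-enal; 2 tert-butyldimethyl(prop-2-yn-1-yloxy)silane
Product: 7 (2Z,4R)-2-bromo-1,7-bis[(tert-butyldimethylsilyl)oxy]hept-2-en-5-yn-4-ol, via alkynylzinc 6 (not isolated)
Conditions: Me2Zn, (S,S)-ProPhenol (10 mol %), Ph3PO (20 mol %), toluene, 4 °C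
Reagents that add atoms: none
Why: Zn–ProPhenol catalysed asymmetric alkynylation of an enal; the dinuclear zinc catalyst delivers the alkynyl group to the Si face of the aldehyde and sets C6 (R here), while the alkenyl bromide is inert to the zinc reagents.

Step 5
Reactants: 7 (2Z,4R)-2-bromo-1,7-bis[(tert-butyldimethylsilyl)oxy]hept-2-en-5-yn-4-ol
Product: 9 (2Z,4R,5Z)-2-bromo-6-iodo-1,7-bis[(tert-butyldimethylsilyl)oxy]hepta-2,5-dien-4-ol, via alkenylaluminate 8 (not isolated)
Conditions: Red-Al, THF, 0 °C; I2, −78 to 0 °C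
Reagents that add atoms: iodine, II
Why: Alkoxide-directed trans-hydroalumination of the propargylic alcohol followed by iodinolysis with retention puts iodine on the distal carbon, cis to the carbinol; the silyl ether does not direct, and the alkenyl bromide and C6 are untouched.

Step 6
Reactants: 9 (2Z,4R,5Z)-2-bromo-6-iodo-1,7-bis[(tert-butyldimethylsilyl)oxy]hepta-2,5-dien-4-ol
Product: 10 (5S)-5-[(1Z)-2-bromo-3-[(tert-butyldimethylsilyl)oxy]prop-1-en-1-yl]-3-{[(tert-butyldimethylsilyl)oxy]methyl}furan-2(5H)-one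
Conditions: PdCl2(PPh3)2 (5 mol %), CO (1 atm), K2CO3, MeCN, rt
Reagents that add atoms: carbon monoxide, [C-]#[O+]
Why: Pd-catalysed carbonylative lactonisation of a (Z)-γ-iodo allylic alcohol; Pd(0) inserts into C–I far faster than C–Br at room temperature, and the C6–O bond is never broken, so the centre is retained (its descriptor becomes S only through CIP priorities).

Step 7
Reactants: 11 but-3-yn-1-ol
Product: 12 (but-3-yn-1-yloxy)triethylsilane
Conditions: TESCl, imidazole, CH2Cl2, 0 °C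
Reagents that add atoms: triethylsilyl chloride, CC[Si](CC)(CC)Cl
Why: Silyl ether protection; a primary TES ether is chosen because it can later be oxidised directly to the C8 aldehyde.

Step 8
Reactants: 12 (but-3-yn-1-yloxy)triethylsilane; 13 oxirane
Product: 16 (E)-4-methyl-6-[(triethylsilyl)oxy]hex-3-en-1-ol, via alkenylalane 14 (not isolated), via lithium alanate 15 (not isolated)
Conditions: Me3Al, Cp2ZrCl2 (20 mol %), CH2Cl2, 0 °C to rt; n-BuLi, THF, −78 °C; oxirane, −78 to 0 °C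
Reagents that add atoms: trimethylaluminium, C[Al](C)C
Why: Negishi Zr-catalysed carboalumination adds Me–Al syn across the terminal alkyne (E-trisubstituted C1=C10 alkene), and the derived alanate opens oxirane with retention of alkene geometry.

Step 9
Reactants: 16 (E)-4-methyl-6-[(triethylsilyl)oxy]hex-3-en-1-ol
Product: 17 (E)-4-methyl-6-[(triethylsilyl)oxy]hex-3-enal
Conditions: Dess–Martin periodinane, NaHCO3, CH2Cl2, 0 °C
Reagents that add atoms: none
Why: Dess–Martin oxidation under buffered, neutral conditions gives the β,γ-unsaturated aldehyde without conjugation; it is used at once.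

Step 10
Reactants: 10 (5S)-5-[(1Z)-2-bromo-3-[(tert-butyldimethylsilyl)oxy]prop-1-en-1-yl]-3-{[(tert-butyldimethylsilyl)oxy]methyl}furan-2(5H)-one; 17 (E)-4-methyl-6-[(triethylsilyl)oxy]hex-3-enal
Product: 18 (5R)-5-[(1Z,3S,5E)-2-{[(tert-butyldimethylsilyl)oxy]methyl}-6-methyl-3,8-bis[(triethylsilyl)oxy]octa-1,5-dien-1-yl]-3-{[(tert-butyldimethylsilyl)oxy]methyl}furan-2(5H)-one
Conditions: CrCl2 (10 mol %), Kishi sulfonamide ligand (11 mol %), proton sponge, NiCl2·neocuproine (5 mol %), Mn, LiCl, TESCl, MeCN, rt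
Reagents that add atoms: triethylsilyl chloride, CC[Si](CC)(CC)Cl
Why: Catalytic asymmetric Nozaki–Hiyama–Kishi coupling; Ni inserts into C–Br with retention of the Z geometry, the chiral Cr(III) complex adds the alkenyl group to one aldehyde face (C3 = S by catalyst control), and TESCl releases the product as its silyl ether.

Step 11
Reactants: 18 (5R)-5-[(1Z,3S,5E)-2-{[(tert-butyldimethylsilyl)oxy]methyl}-6-methyl-3,8-bis[(triethylsilyl)oxy]octa-1,5-dien-1-yl]-3-{[(tert-butyldimethylsilyl)oxy]methyl}furan-2(5H)-one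
Product: 19 (5R)-5-[(1Z,3S,5E)-2-{[(tert-butyldimethylsilyl)oxy]methyl}-6-methyl-8-oxo-3-[(triethylsilyl)oxy]octa-1,5-dien-1-yl]-3-{[(tert-butyldimethylsilyl)oxy]methyl}furan-2(5H)-one
Conditions: (COCl)2, DMSO, CH2Cl2, −78 to −40 °C; Et3N, −78 °C, cold buffered quench
Reagents that add atoms: none
Why: Swern conditions oxidise a primary TES ether directly (silyl ether to alkoxysulfonium) while secondary TES and TBS ethers survive; the cold quench protects the labile butenolide C6–H and the β,γ-unsaturated aldehyde.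

Step 12
Reactants: 19 (5R)-5-[(1Z,3S,5E)-2-{[(tert-butyldimethylsilyl)oxy]methyl}-6-methyl-8-oxo-3-[(triethylsilyl)oxy]octa-1,5-dien-1-yl]-3-{[(tert-butyldimethylsilyl)oxy]methyl}furan-2(5H)-one
Product: 21 (3S,6R,7R,8R)-15-[(tert-butyldimethylsilyl)oxy]-8-hydroxy-3-[(triethylsilyl)oxy]germacra-1(10)E,4Z,11(13)-trien-12,6-olide, via samarium enolate 20 (not isolated)
Conditions: SmI2 (2.5 equiv), THF, 2 mM, slow addition of 19, −78 °C to rt; aq. NH4Cl
Reagents that add atoms: none
Why: Proposed new method: a 10-exo-trig ketyl–olefin radical macrocyclisation ended by E1cB loss of silanolate, in which SmI2 reduces only the aldehyde, the C8 ketyl adds to C7 of the butenolide anti to the C5 side chain (trans-lactone, 7R), a Sm(III) bridge between ketyl oxygen and lactone carbonyl with the tether passing outside the C6–C7 bond gives 8R, and the second electron forms a samarium enolate that expels TBSO– to give the exo-methylene; the closest known chemistry is the intermolecular SmI2 ketyl–butenolide/acrylate lactone synthesis and SmI2 ketyl–olefin medium-ring cyclisations.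

Step 13
Reactants: 21 (3S,6R,7R,8R)-15-[(tert-butyldimethylsilyl)oxy]-8-hydroxy-3-[(triethylsilyl)oxy]germacra-1(10)E,4Z,11(13)-trien-12,6-olide; 22 methacryloyl chloride
Product: 23 (3S,6R,7R,8R)-15-[(tert-butyldimethylsilyl)oxy]-8-(methacryloyloxy)-3-[(triethylsilyl)oxy]germacra-1(10)E,4Z,11(13)-trien-12,6-olide
Conditions: Et3N, DMAP (cat.), CH2Cl2, 0 °C
Reagents that add atoms: none
Why: DMAP-catalysed acylation of the only free hydroxyl, with retention at C8.

Step 14
Reactants: 23 (3S,6R,7R,8R)-15-[(tert-butyldimethylsilyl)oxy]-8-(methacryloyloxy)-3-[(triethylsilyl)oxy]germacra-1(10)E,4Z,11(13)-trien-12,6-olide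
Product: 24 (1R,3S,6R,7R,8R,10R)-15-[(tert-butyldimethylsilyl)oxy]-1,10-epoxy-8-(methacryloyloxy)-3-[(triethylsilyl)oxy]germacra-4Z,11(13)-dien-12,6-olide
Conditions: mCPBA, NaHCO3, CH2Cl2, 0 °C
Reagents that add atoms: 3-chloroperbenzoic acid, OOC(=O)c1cccc(Cl)c1
Why: Prilezhaev epoxidation picks the only electron-rich alkene (the 4,5-olefin carries three allylic C–O bonds, the other two are acrylate-type) and should attack the outer face of the E-1(10) alkene in the C14-syn conformer, giving the 1R,10R epoxide common to this family.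

Step 15
Reactants: 24 (1R,3S,6R,7R,8R,10R)-15-[(tert-butyldimethylsilyl)oxy]-1,10-epoxy-8-(methacryloyloxy)-3-[(triethylsilyl)oxy]germacra-4Z,11(13)-dien-12,6-olide
Product: 25 (1R,3S,6R,7R,8R,10R)-1,10-epoxy-3,15-dihydroxy-8-(methacryloyloxy)germacra-4Z,11(13)-dien-12,6-olide
Conditions: HF·pyridine, pyridine, THF, 0 °C to rt
Reagents that add atoms: none
Why: Fluoride-mediated desilylation removes both silyl ethers; pyridine buffering spares the epoxide, the methacrylate and the α-methylene lactone.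

## Compound list

1 | prop-2-yn-1-ol | C#CCO | starting material
2 | tert-butyldimethyl(prop-2-yn-1-yloxy)silane | C#CCO[Si](C)(C)C(C)(C)C | intermediate
3 | {3-[(tert-butyldimethylsilyl)oxy]prop-1-yn-1-yl}lithium | [Li]C#CCO[Si](C)(C)C(C)(C)C | intermediate
4 | 4-[(tert-butyldimethylsilyl)oxy]but-2-ynal | O=CC#CCO[Si](C)(C)C(C)(C)C | intermediate
5 | (Z)-3-bromo-4-[(tert-butyldimethylsilyl)oxy]but-2-enal | O=C/C=C(\Br)CO[Si](C)(C)C(C)(C)C | intermediate
6 | methyl{3-[(tert-butyldimethylsilyl)oxy]prop-1-yn-1-yl}zinc | C[Zn]C#CCO[Si](C)(C)C(C)(C)C | intermediate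
7 | (2Z,4R)-2-bromo-1,7-bis[(tert-butyldimethylsilyl)oxy]hept-2-en-5-yn-4-ol | Br/C(CO[Si](C)(C)C(C)(C)C)=C\[C@@H](O)C#CCO[Si](C)(C)C(C)(C)C | intermediate
8 | sodium cyclic alkenyl(alkoxy)bis(2-methoxyethoxy)aluminate from 7 (Al on C11 and on O6) | [Na+].COCCO[Al-]1(OCCOC)O[C@H](/C=C(\Br)CO[Si](C)(C)C(C)(C)C)C=C1CO[Si](C)(C)C(C)(C)C | intermediate
9 | (2Z,4R,5Z)-2-bromo-6-iodo-1,7-bis[(tert-butyldimethylsilyl)oxy]hepta-2,5-dien-4-ol | Br/C(CO[Si](C)(C)C(C)(C)C)=C\[C@@H](O)/C=C(\I)CO[Si](C)(C)C(C)(C)C | intermediate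
10 | (5S)-5-[(1Z)-2-bromo-3-[(tert-butyldimethylsilyl)oxy]prop-1-en-1-yl]-3-{[(tert-butyldimethylsilyl)oxy]methyl}furan-2(5H)-one | Br/C(CO[Si](C)(C)C(C)(C)C)=C\[C@H]1OC(=O)C(CO[Si](C)(C)C(C)(C)C)=C1 | intermediate
11 | but-3-yn-1-ol | C#CCCO | starting material
12 | (but-3-yn-1-yloxy)triethylsilane | C#CCCO[Si](CC)(CC)CC | intermediate
13 | oxirane | C1CO1 | starting material
14 | (E)-dimethyl{2-methyl-4-[(triethylsilyl)oxy]but-1-en-1-yl}alane | C[Al](C)/C=C(\C)CCO[Si](CC)(CC)CC | intermediate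
15 | lithium (E)-butyldimethyl{2-methyl-4-[(triethylsilyl)oxy]but-1-en-1-yl}alanate | [Li+].CCCC[Al-](C)(C)/C=C(\C)CCO[Si](CC)(CC)CC | intermediate
16 | (E)-4-methyl-6-[(triethylsilyl)oxy]hex-3-en-1-ol | OCC/C=C(\C)CCO[Si](CC)(CC)CC | intermediate
17 | (E)-4-methyl-6-[(triethylsilyl)oxy]hex-3-enal | O=CC/C=C(\C)CCO[Si](CC)(CC)CC | intermediate
18 | (5R)-5-[(1Z,3S,5E)-2-{[(tert-butyldimethylsilyl)oxy]methyl}-6-methyl-3,8-bis[(triethylsilyl)oxy]octa-1,5-dien-1-yl]-3-{[(tert-butyldimethylsilyl)oxy]methyl}furan-2(5H)-one | CC[Si](CC)(CC)OCC/C(C)=C/C[C@H](O[Si](CC)(CC)CC)/C(CO[Si](C)(C)C(C)(C)C)=C\[C@H]1OC(=O)C(CO[Si](C)(C)C(C)(C)C)=C1 | intermediate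
19 | (5R)-5-[(1Z,3S,5E)-2-{[(tert-butyldimethylsilyl)oxy]methyl}-6-methyl-8-oxo-3-[(triethylsilyl)oxy]octa-1,5-dien-1-yl]-3-{[(tert-butyldimethylsilyl)oxy]methyl}furan-2(5H)-one | O=CC/C(C)=C/C[C@H](O[Si](CC)(CC)CC)/C(CO[Si](C)(C)C(C)(C)C)=C\[C@H]1OC(=O)C(CO[Si](C)(C)C(C)(C)C)=C1 | intermediate
20 | cyclised bis(diiodosamarium) species: C8 alkoxide and C12 lactone enolate still carrying 13-OTBS | I[Sm](I)O[C@@H]1C/C(C)=C/C[C@H](O[Si](CC)(CC)CC)/C(CO[Si](C)(C)C(C)(C)C)=C\[C@H]2OC(O[Sm](I)I)=C(CO[Si](C)(C)C(C)(C)C)[C@@H]21 | intermediate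
21 | (3S,6R,7R,8R)-15-[(tert-butyldimethylsilyl)oxy]-8-hydroxy-3-[(triethylsilyl)oxy]germacra-1(10)E,4Z,11(13)-trien-12,6-olide | O[C@@H]1C/C(C)=C/C[C@H](O[Si](CC)(CC)CC)/C(CO[Si](C)(C)C(C)(C)C)=C\[C@H]2OC(=O)C(=C)[C@@H]21 | intermediate
22 | methacryloyl chloride | C=C(C)C(=O)Cl | starting material
23 | (3S,6R,7R,8R)-15-[(tert-butyldimethylsilyl)oxy]-8-(methacryloyloxy)-3-[(triethylsilyl)oxy]germacra-1(10)E,4Z,11(13)-trien-12,6-olide | C=C(C)C(=O)O[C@@H]1C/C(C)=C/C[C@H](O[Si](CC)(CC)CC)/C(CO[Si](C)(C)C(C)(C)C)=C\[C@H]2OC(=O)C(=C)[C@@H]21 | intermediate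
24 | (1R,3S,6R,7R,8R,10R)-15-[(tert-butyldimethylsilyl)oxy]-1,10-epoxy-8-(methacryloyloxy)-3-[(triethylsilyl)oxy]germacra-4Z,11(13)-dien-12,6-olide | C=C(C)C(=O)O[C@@H]1C[C@@]2(C)O[C@@H]2C[C@H](O[Si](CC)(CC)CC)/C(CO[Si](C)(C)C(C)(C)C)=C\[C@H]2OC(=O)C(=C)[C@@H]21 | intermediate
25 | (1R,3S,6R,7R,8R,10R)-1,10-epoxy-3,15-dihydroxy-8-(methacryloyloxy)germacra-4Z,11(13)-dien-12,6-olide (CNP0496616.1) | C=C(C)C(=O)O[C@@H]1C[C@@]2(C)O[C@@H]2C[C@H](O)/C(CO)=C\[C@H]2OC(=O)C(=C)[C@@H]21 | target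

## Step count and risk

Total steps: 15. Longest linear sequence: 12 (steps 1–6, then 10–15); steps 7–9 form the side branch.

Most likely to fail, 1: step 12, the radical macrocyclisation. Pinacol dimerisation, simple aldehyde reduction or protonation of the enolate before silanolate loss could compete with ten-membered ring closure, and the C8 configuration rests on a chelate model. The fallback keeps the ketyl–butenolide addition but runs it between two molecules and closes the ring by a Ni/Cr coupling at C3–C4. It sets out from 16 and 10 and returns at 23. Alcohol 16 is etherified (NaH, PMBCl) to PMB ether F1. Direct Swern oxidation of its primary TES ether gives aldehyde F2. SmI2 in THF couples F2 with butenolide 10 (addition anti to the C5 side chain, loss of silanolate) to give hydroxy α-methylene lactone F3. Methacryloyl chloride gives methacrylate F4, DDQ frees primary alcohol F5, and Dess–Martin oxidation gives aldehyde F6. Intramolecular CrCl2/NiCl2 coupling of the alkenyl bromide with the aldehyde at high dilution closes the ring to 3-hydroxy macrocycle F7. TESOTf/2,6-lutidine then gives 23.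

Most likely to fail, 2: step 14, the late epoxidation. Facial selectivity depends on the macrocycle conformation, and the 4,5-alkene could compete. The fallback installs the epoxide under reagent control before ring closure. It sets out from 18 and returns at 24. Shi epoxidation of 18 (D-fructose-derived ketone, Oxone, buffered MeCN/DMM/H2O, 0 °C; R,R-selective for E-trisubstituted alkenes) gives epoxide F8. Swern oxidation of the primary TES ether gives epoxy aldehyde F9, which is used cold and at once because β,γ-epoxy aldehydes eliminate easily. The SmI2 ring closure of step 12 gives epoxy macrocyclic alcohol F10. Methacryloyl chloride then gives 24.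

Most likely to fail, 3: step 10, the asymmetric Ni/Cr coupling. The trisubstituted alkenyl bromide is less reactive than an iodide, and C3 is set only by the catalyst, far from C6. The fallback sets C3 by ketone reduction instead. It sets out from 10 and 17 and returns at 18. Stoichiometric, ligand-free CrCl2/NiCl2 coupling in DMSO gives the C3-epimeric alcohols F11. Dess–Martin oxidation gives enone F12. (R)-CBS/catecholborane reduction, with the alkenyl group as the large substituent, gives the 3S alcohol F13. TESCl/imidazole then gives 18.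

Further compounds

F1 | step 12 | (E)-triethyl({6-[(4-methoxybenzyl)oxy]-3-methylhex-3-en-1-yl}oxy)silane | CC[Si](CC)(CC)OCC/C(C)=C/CCOCc1ccc(OC)cc1
F2 | step 12 | (E)-6-[(4-methoxybenzyl)oxy]-3-methylhex-3-enal | O=CC/C(C)=C/CCOCc1ccc(OC)cc1
F3 | step 12 | (4R,5S)-5-[(1Z)-2-bromo-3-[(tert-butyldimethylsilyl)oxy]prop-1-en-1-yl]-4-{(1R,3E)-1-hydroxy-6-[(4-methoxybenzyl)oxy]-3-methylhex-3-en-1-yl}-3-methylidenedihydrofuran-2(3H)-one | O[C@H](C/C(C)=C/CCOCc1ccc(OC)cc1)[C@H]1C(=C)C(=O)O[C@@H]1/C=C(\Br)CO[Si](C)(C)C(C)(C)C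
F4 | step 12 | methacrylate ester of F3 at the C8 hydroxyl | C=C(C)C(=O)O[C@H](C/C(C)=C/CCOCc1ccc(OC)cc1)[C@H]1C(=C)C(=O)O[C@@H]1/C=C(\Br)CO[Si](C)(C)C(C)(C)C
F5 | step 12 | primary alcohol from PMB removal of F4 | C=C(C)C(=O)O[C@H](C/C(C)=C/CCO)[C@H]1C(=C)C(=O)O[C@@H]1/C=C(\Br)CO[Si](C)(C)C(C)(C)C
F6 | step 12 | C3 aldehyde from oxidation of F5 | C=C(C)C(=O)O[C@H](C/C(C)=C/CC=O)[C@H]1C(=C)C(=O)O[C@@H]1/C=C(\Br)CO[Si](C)(C)C(C)(C)C
F7 | step 12 | (3S,6R,7R,8R)-15-[(tert-butyldimethylsilyl)oxy]-3-hydroxy-8-(methacryloyloxy)germacra-1(10)E,4Z,11(13)-trien-12,6-olide | C=C(C)C(=O)O[C@@H]1C/C(C)=C/C[C@H](O)/C(CO[Si](C)(C)C(C)(C)C)=C\[C@H]2OC(=O)C(=C)[C@@H]21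
F8 | step 14 | (1R,10R)-1,10-epoxide of 18 | CC[Si](CC)(CC)OCC[C@@]1(C)O[C@@H]1C[C@H](O[Si](CC)(CC)CC)/C(CO[Si](C)(C)C(C)(C)C)=C\[C@H]2OC(=O)C(CO[Si](C)(C)C(C)(C)C)=C2
F9 | step 14 | (1R,10R)-1,10-epoxide of seco-aldehyde 19 | O=CC[C@@]1(C)O[C@@H]1C[C@H](O[Si](CC)(CC)CC)/C(CO[Si](C)(C)C(C)(C)C)=C\[C@H]2OC(=O)C(CO[Si](C)(C)C(C)(C)C)=C2
F10 | step 14 | (1R,3S,6R,7R,8R,10R)-15-[(tert-butyldimethylsilyl)oxy]-1,10-epoxy-8-hydroxy-3-[(triethylsilyl)oxy]germacra-4Z,11(13)-dien-12,6-olide | O[C@@H]1C[C@@]2(C)O[C@@H]2C[C@H](O[Si](CC)(CC)CC)/C(CO[Si](C)(C)C(C)(C)C)=C\[C@H]2OC(=O)C(=C)[C@@H]21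
F11 | step 10 | C3-epimeric mixture of the free 3-hydroxy analogue of 18 | CC[Si](CC)(CC)OCC/C(C)=C/CC(O)/C(CO[Si](C)(C)C(C)(C)C)=C\[C@H]1OC(=O)C(CO[Si](C)(C)C(C)(C)C)=C1
F12 | step 10 | 3-oxo analogue of 18 (enone) | CC[Si](CC)(CC)OCC/C(C)=C/CC(=O)/C(CO[Si](C)(C)C(C)(C)C)=C\[C@H]1OC(=O)C(CO[Si](C)(C)C(C)(C)C)=C1
F13 | step 10 | (3S)-3-hydroxy analogue of 18 | CC[Si](CC)(CC)OCC/C(C)=C/C[C@H](O)/C(CO[Si](C)(C)C(C)(C)C)=C\[C@H]1OC(=O)C(CO[Si](C)(C)C(C)(C)C)=C1
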